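The rate constants were drawn at random within sensible limits.

Slowness came first: I expected so little to react that I could freeze the fractions of the charge.

    second substrate + catalyst ⇌ idle complex, settled at all times (K1 = 130 /M)
    starting material + coupling partner + catalyst → catalyst + target (k2 = 0.49 /M²/s)
    starting material + target → side product (k3 = 1.6 × 10⁻⁴ /M/s)
    second substrate + coupling partner + catalyst → catalyst + second product (k4 = 0.12 /M²/s)

| setting | Monday's | Friday's | Saturday's | Sunday's |
|---|---|---|---|---|
| starting material | 0.50 M (fed, over 10 min) | 0.50 M | 0.50 M | 0.50 M |
| coupling partner | 0.550 M | 0.550 M | 0.550 M | 0.550 M |
| second substrate | 0.250 M | 0.250 M | 0.250 M (fed, over 10 min) | 0.250 M (in portions, 2, over 10 min) |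
| catalyst | 1.0 mM | 1.0 mM | 1.0 mM | 1.0 mM |
| time | 50 min | 50 min | 50 min | 50 min |
| remark | all else is in the flask from the start; the feed brings no volume worth counting | everything together at the start | all else is in the flask from the start; the feed brings no volume worth counting | first portion at the start, last at 10 min |

- percent here means starting material units held: one side product counts as two
- run time (Monday's): 50 min

* which flask leads in share of target in target plus side product ("all alike" within 1.5 percentage points) (Monday's / Friday's / Saturday's / Sunday's / all alike)
* share of target in target plus side product at the end, Monday's
* share of target in target plus side product at the end, Friday's
* share of target in target plus side product at the end, Saturday's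
* share of target in target plus side product at the end, Sunday's

With the full second substrate, step 1 left a free fraction of catalyst of 0.0299. The half-life of starting material by step 2, 43 min on the whole catalyst, thus stretched to 1438 min, much longer than the run. I froze starting material and coupling partner at their charges.

Target then met a pseudo-first-order loss. I called it the hazard, step 3's constant times the starting material charged: 0.00480 /min. If a fraction s of the target formed survives, the share is s over two minus s, since each lost target counts twice in side product.

I counted births in minutes at the full-dose rate. On Monday's, births and hazard both followed the fed starting material, so its clock lost half the feed time. On Saturday's, I integrated the free fraction over the feed, and those births centred a quarter of the way through it. On Sunday's, the first portion raised the free fraction until the last one came. Every flask then added 40.0 min of later births, whose mean survival was 0.910.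

- Monday's: early births 5.00 min, survival 0.899, share 81.7%
- Friday's: early births 10 min, survival 0.889, share 80.0%
- Sunday's: early births 19.4 min, survival 0.876, share 77.9%
- Saturday's: early births 36.2 min, survival 0.856, share 74.8%

Reading down, early births grow and the share falls. Saturday's early target waited 47.5 min, longer than the 20.0 min of later target. Monday's led Friday's by 1.7 percentage points, just over the margin, so I chose Monday's.

The forecast also chose Monday's: 81.8% for Monday's, 80.2% for Friday's, 75.3% for Saturday's and 78.2% for Sunday's. “Monday leads, narrowly beyond the 1.5-point margin.” Its Saturday's figure stood 0.5 points above mine.

The simulation led with Monday's: 81.8% for Monday's, 80.2% for Friday's, 75.1% for Saturday's and 78.1% for Sunday's.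

Saturday's readings of target and side product give a survival of 0.858, against my 0.856. The neighbouring flask was Saturday's with 0.30 M of starting material. I kept the birth-minutes per unit charged, but the hazard fell to 0.00288 /min. I reckoned its survival at 0.910 and its share at 83.5%. That neighbouring flask gave a share of 83.8%, with target at 3.29% of its own charge.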